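**Retrosynthetic overview**
- The target comes from its pentabenzyl ether by hydrogenolysis of the five aryl benzyl ethers (last step).
- Both rings are cut at their benzylic C–O bonds (C3–O2 of the lactone, C6–O5 of the tetrahydrofuran). This leads back to an open-chain hydroxy pyrrolidine amide with two benzylic carbinols. One acid-triggered cascade makes both C–O bonds, lactone ring first and tetrahydrofuran ring second, and sets C3 and C6.
- The hydroxy amide comes from aminolysis of a trans-3,4-disubstituted butyrolactone, whose C6a–C6 bond is made by a lactone enolate aldol with 3,4-bis(benzyloxy)benzaldehyde (sets C6a).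
- The beta-substituted butyrolactone comes from an L-proline cross-aldol of methyl 4-oxobutanoate with 3,4,5-tris(benzyloxy)benzaldehyde, then reduction and lactonization (sets C3a, the only centre taken from asymmetric catalysis).

Assumption: both benzyl-protected aldehydes are bought as such; the carbinol made in step 2 is an epimer mixture and is written without a descriptor; atom labels C1, O2, C3, C3a, C4, O5, C6, C6a are those of the target ring system.

**Step 1**
Reactants: 1 3,4,5-tris(benzyloxy)benzaldehyde; 2 methyl 4-oxobutanoate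
Product: 5 (4R)-4-{(R)-hydroxy[3,4,5-tris(benzyloxy)phenyl]methyl}dihydrofuran-2(3H)-one, via aldol aldehyde 3 (not isolated), via diol ester 4 (not isolated)
Conditions: L-proline (20 mol%), DMF, 4 °C, 48 h, 2 added slowly (2 equiv); then NaBH4, MeOH, 0 °C; 1 M HCl work-up
Reagents that add atoms: none
Why: Proline enamine cross-aldol (List–Houk transition state): the (E)-enamine of 2 adds to the Re face of 1 through the carboxylic-acid-bound chair, which fixes C3a (and the anti carbinol at C3, whose configuration is irrelevant later); NaBH4 then reduces the formyl group and the primary alkoxide lactonizes onto the methyl ester.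

**Step 2**
Reactants: 5 (4R)-4-{(R)-hydroxy[3,4,5-tris(benzyloxy)phenyl]methyl}dihydrofuran-2(3H)-one; 6 3,4-bis(benzyloxy)benzaldehyde
Product: 7 (3S,4R)-3-{[3,4-bis(benzyloxy)phenyl](hydroxy)methyl}-4-{(R)-hydroxy[3,4,5-tris(benzyloxy)phenyl]methyl}dihydrofuran-2(3H)-one
Conditions: LiN(SiMe3)2 (2.2 equiv), THF, −78 °C, 1 h; then 6, −78 °C, 1 h; AcOH quench at −78 °C
Reagents that add atoms: none
Why: Lithium dianion aldol of a beta-substituted gamma-butyrolactone: the aldehyde adds to the enolate face anti to the C4 substituent, which sets C6a (3,4-trans); the new carbinol forms as an epimer mixture that step 4 erases.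

**Step 3**
Reactants: 7 (3S,4R)-3-{[3,4-bis(benzyloxy)phenyl](hydroxy)methyl}-4-{(R)-hydroxy[3,4,5-tris(benzyloxy)phenyl]methyl}dihydrofuran-2(3H)-one
Product: 8 (2S,3R,4R)-2-{[3,4-bis(benzyloxy)phenyl](hydroxy)methyl}-4-hydroxy-3-(hydroxymethyl)-1-(pyrrolidin-1-yl)-4-[3,4,5-tris(benzyloxy)phenyl]butan-1-one
Conditions: pyrrolidine (4 equiv), AlMe3 (4 equiv), CH2Cl2, 0 °C to rt, 3 h; aq. KNaC4H4O6
Reagents that add atoms: pyrrolidine, C1CCNC1
Why: Weinreb-type aminolysis (dimethylaluminium amide opening of a lactone) attacks only the acyl carbon, so no stereocentre is touched; it frees the C4 hydroxyl and turns the carboxyl group into a tertiary amide that is a strong internal O-nucleophile and cannot decarboxylate.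

**Step 4**
Reactants: 8 (2S,3R,4R)-2-{[3,4-bis(benzyloxy)phenyl](hydroxy)methyl}-4-hydroxy-3-(hydroxymethyl)-1-(pyrrolidin-1-yl)-4-[3,4,5-tris(benzyloxy)phenyl]butan-1-one
Product: 11 (3S,3aR,6S,6aS)-6-[3,4-bis(benzyloxy)phenyl]-3-[3,4,5-tris(benzyloxy)phenyl]tetrahydro-1H,3H-furo[3,4-c]furan-1-one, via iminium ether 9 (not isolated), via hydroxy lactone 10 (not isolated)
Conditions: TsOH·H2O (1.3 equiv), CH2Cl2–(CF3)2CHOH 9:1, 0.02 M, 0 °C, 1 h; aq. NaHCO3
Reagents that add atoms: water, O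
Why: Proposed new method: a Brønsted-acid-promoted, stereoconvergent double dehydrative cyclization in which both benzylic alcohols ionize to alkoxyaryl-stabilized cations; the C3 cation is captured 5-exo by the amide oxygen to give cyclic iminium ether 9, which the released water hydrolyses with C–N cleavage (acidic medium) to lactone 10, and the C6 cation is then captured by the C4 hydroxyl to close the tetrahydrofuran; in each closure allylic 1,3-strain in the planar cation puts H3a or H6a syn to the aryl group, so the aryl group ends trans to the neighbouring ring substituent, which sets C3 (S) and C6 (S) whatever the carbinol configurations were (net inversion at C3); once the lactone is closed the remaining cation and the other arene lie on opposite ring faces, so Friedel–Crafts tetralin formation is geometrically excluded; closest known reaction types are the acid-mediated SN1 cyclodehydration of benzylic 1,4-diols to furofuran lignans and amide-oxygen participation (iminolactonization) in halolactonization of unsaturated amides.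

**Step 5**
Reactants: 11 (3S,3aR,6S,6aS)-6-[3,4-bis(benzyloxy)phenyl]-3-[3,4,5-tris(benzyloxy)phenyl]tetrahydro-1H,3H-furo[3,4-c]furan-1-one
Product: 12 (3S,3aR,6S,6aS)-6-(3,4-dihydroxyphenyl)-3-(3,4,5-trihydroxyphenyl)tetrahydro-1H,3H-furo[3,4-c]furan-1-one
Conditions: H2 (1 atm), 10% Pd/C, THF–EtOAc, rt, stopped after uptake of 5 equiv H2; argon work-up
Reagents that add atoms: none
Why: Heterogeneous hydrogenolysis: aryl O-benzyl bonds are cleaved on palladium much faster than the ring C–O bonds at C3 and C6 in a neutral aprotic solvent, so the five phenols are freed without touching a stereocentre.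

**Compound list**
1 | 3,4,5-tris(benzyloxy)benzaldehyde | O=Cc1cc(OCc2ccccc2)c(OCc2ccccc2)c(OCc2ccccc2)c1 | starting material
2 | methyl 4-oxobutanoate | COC(=O)CCC=O | starting material
3 | methyl (3S,4R)-3-formyl-4-hydroxy-4-[3,4,5-tris(benzyloxy)phenyl]butanoate | COC(=O)C[C@H](C=O)[C@@H](O)c1cc(OCc2ccccc2)c(OCc2ccccc2)c(OCc2ccccc2)c1 | intermediate
4 | methyl (3R,4R)-4-hydroxy-3-(hydroxymethyl)-4-[3,4,5-tris(benzyloxy)phenyl]butanoate | COC(=O)C[C@H](CO)[C@@H](O)c1cc(OCc2ccccc2)c(OCc2ccccc2)c(OCc2ccccc2)c1 | intermediate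
5 | (4R)-4-{(R)-hydroxy[3,4,5-tris(benzyloxy)phenyl]methyl}dihydrofuran-2(3H)-one | O=C1C[C@H](CO1)[C@@H](O)c1cc(OCc2ccccc2)c(OCc2ccccc2)c(OCc2ccccc2)c1 | intermediate
6 | 3,4-bis(benzyloxy)benzaldehyde | O=Cc1ccc(OCc2ccccc2)c(OCc2ccccc2)c1 | starting material
7 | (3S,4R)-3-{[3,4-bis(benzyloxy)phenyl](hydroxy)methyl}-4-{(R)-hydroxy[3,4,5-tris(benzyloxy)phenyl]methyl}dihydrofuran-2(3H)-one | O=C1OC[C@H]([C@@H](O)c2cc(OCc3ccccc3)c(OCc3ccccc3)c(OCc3ccccc3)c2)[C@H]1C(O)c1ccc(OCc2ccccc2)c(OCc2ccccc2)c1 | intermediate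
8 | (2S,3R,4R)-2-{[3,4-bis(benzyloxy)phenyl](hydroxy)methyl}-4-hydroxy-3-(hydroxymethyl)-1-(pyrrolidin-1-yl)-4-[3,4,5-tris(benzyloxy)phenyl]butan-1-one | O=C(N1CCCC1)[C@H](C(O)c1ccc(OCc2ccccc2)c(OCc2ccccc2)c1)[C@H](CO)[C@@H](O)c1cc(OCc2ccccc2)c(OCc2ccccc2)c(OCc2ccccc2)c1 | intermediate
9 | 1-[(3S,4R,5S)-3-{[3,4-bis(benzyloxy)phenyl](hydroxy)methyl}-4-(hydroxymethyl)-5-[3,4,5-tris(benzyloxy)phenyl]oxolan-2-ylidene]pyrrolidin-1-ium 4-methylbenzenesulfonate | OC[C@@H]1[C@@H](c2cc(OCc3ccccc3)c(OCc3ccccc3)c(OCc3ccccc3)c2)OC(=[N+]2CCCC2)[C@@H]1C(O)c1ccc(OCc2ccccc2)c(OCc2ccccc2)c1.Cc1ccc(cc1)S(=O)(=O)[O-] | intermediate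
10 | (3S,4R,5S)-3-{[3,4-bis(benzyloxy)phenyl](hydroxy)methyl}-4-(hydroxymethyl)-5-[3,4,5-tris(benzyloxy)phenyl]dihydrofuran-2(3H)-one | OC[C@@H]1[C@@H](c2cc(OCc3ccccc3)c(OCc3ccccc3)c(OCc3ccccc3)c2)OC(=O)[C@@H]1C(O)c1ccc(OCc2ccccc2)c(OCc2ccccc2)c1 | intermediate
11 | (3S,3aR,6S,6aS)-6-[3,4-bis(benzyloxy)phenyl]-3-[3,4,5-tris(benzyloxy)phenyl]tetrahydro-1H,3H-furo[3,4-c]furan-1-one | O=C1O[C@H](c2cc(OCc3ccccc3)c(OCc3ccccc3)c(OCc3ccccc3)c2)[C@H]2CO[C@H](c3ccc(OCc4ccccc4)c(OCc4ccccc4)c3)[C@@H]12 | intermediate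
12 | (3S,3aR,6S,6aS)-6-(3,4-dihydroxyphenyl)-3-(3,4,5-trihydroxyphenyl)tetrahydro-1H,3H-furo[3,4-c]furan-1-one | O=C1O[C@H](c2cc(O)c(O)c(O)c2)[C@H]2CO[C@H](c3ccc(O)c(O)c3)[C@@H]12 | target

**Totals and risks**
Total step count: 5. Longest linear sequence: 5 steps (1 and 2 to 12).

The three steps most likely to fail:

Step 4 (the new cascade). It may give Friedel–Crafts tetralins, the alkene from loss of H6a, lactone 7 by acyl transfer to O4, or C3/C6 epimers. The fallback uses known chemistry only: it corrects C3 before the second aryl group is brought in, so that the lactone can later be moved with retention. It sets out from 5. Mitsunobu inversion (PPh3, DIAD, 4-nitrobenzoic acid, THF, 0 °C) gives the inverted ester (S)-[(3R)-5-oxooxolan-3-yl][3,4,5-tris(benzyloxy)phenyl]methyl 4-nitrobenzoate F1. Methanolysis (NaN3, MeOH, 40 °C) frees the syn lactone (4R)-4-{(S)-hydroxy[3,4,5-tris(benzyloxy)phenyl]methyl}dihydrofuran-2(3H)-one F2. The dianion aldol with 6 under the conditions of step 2 gives the syn diol lactone (3S,4R)-3-{[3,4-bis(benzyloxy)phenyl](hydroxy)methyl}-4-{(S)-hydroxy[3,4,5-tris(benzyloxy)phenyl]methyl}dihydrofuran-2(3H)-one F3. Catalytic NaH in THF at 0 °C then shifts the acyl group from O4 to the C3 alkoxide with retention (translactonization). This gives 10, where the fallback comes back to the route; 10 is closed to 11 with catalytic TsOH·H2O in CH2Cl2 at 0 °C, the known SN1 etherification of furofuran lignan diols.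

Step 5. The ring C–O bonds at C3 and C6 can be hydrogenolysed once the phenols are free, and the pyrogallol and catechol rings oxidize in air. The fallback sets out from 11 and changes the end-game so that free phenols never sit on the catalyst. Hydrogenolysis in the presence of Ac2O and NaOAc (H2, 10% Pd/C, EtOAc, rt) acetylates each phenol as it is freed and gives the air-stable pentaacetate (3S,3aR,6S,6aS)-6-(3,4-diacetoxyphenyl)-3-(3,4,5-triacetoxyphenyl)tetrahydro-1H,3H-furo[3,4-c]furan-1-one F4. Its acetoxyaryl rings no longer activate the benzylic C–O bonds. NH4OAc in MeOH–H2O at rt under argon then removes the five aryl acetates without opening the lactone, and the fallback comes back at 12.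

Step 2. The dianion may add sluggishly to the electron-rich aldehyde or undergo retro-aldol on warming. The fallback sets out from 5 and replaces the lithium dianion by a Lewis-acid aldol of a silyl ketene acetal. Silylation (t-BuMe2SiCl, imidazole, DMF) gives the silyl ether (4R)-4-{(R)-[tert-butyl(dimethyl)silyl]oxy[3,4,5-tris(benzyloxy)phenyl]methyl}dihydrofuran-2(3H)-one F5. LiN(i-Pr)2 and Me3SiCl in THF at −78 °C give the ketene acetal {[(3R)-3-{(R)-[tert-butyl(dimethyl)silyl]oxy[3,4,5-tris(benzyloxy)phenyl]methyl}-2,3-dihydrofuran-5-yl]oxy}trimethylsilane F6. Mukaiyama aldol with 6 (BF3·OEt2, CH2Cl2, −78 °C, open transition state, attack anti to the C4 substituent) gives the protected diol lactone (3S,4R)-3-{[3,4-bis(benzyloxy)phenyl](hydroxy)methyl}-4-{(R)-[tert-butyl(dimethyl)silyl]oxy[3,4,5-tris(benzyloxy)phenyl]methyl}dihydrofuran-2(3H)-one F7. Bu4NF buffered with AcOH in THF at 0 °C removes the silyl ether, and the fallback comes back at 7.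

**Further compounds**
F1 | step 4 | (S)-[(3R)-5-oxooxolan-3-yl][3,4,5-tris(benzyloxy)phenyl]methyl 4-nitrobenzoate | O=C1C[C@H](CO1)[C@H](OC(=O)c1ccc(cc1)[N+](=O)[O-])c1cc(OCc2ccccc2)c(OCc2ccccc2)c(OCc2ccccc2)c1
F2 | step 4 | (4R)-4-{(S)-hydroxy[3,4,5-tris(benzyloxy)phenyl]methyl}dihydrofuran-2(3H)-one | O=C1C[C@H](CO1)[C@H](O)c1cc(OCc2ccccc2)c(OCc2ccccc2)c(OCc2ccccc2)c1
F3 | step 4 | (3S,4R)-3-{[3,4-bis(benzyloxy)phenyl](hydroxy)methyl}-4-{(S)-hydroxy[3,4,5-tris(benzyloxy)phenyl]methyl}dihydrofuran-2(3H)-one | O=C1OC[C@H]([C@H](O)c2cc(OCc3ccccc3)c(OCc3ccccc3)c(OCc3ccccc3)c2)[C@H]1C(O)c1ccc(OCc2ccccc2)c(OCc2ccccc2)c1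
F4 | step 5 | (3S,3aR,6S,6aS)-6-(3,4-diacetoxyphenyl)-3-(3,4,5-triacetoxyphenyl)tetrahydro-1H,3H-furo[3,4-c]furan-1-one | O=C1O[C@H](c2cc(OC(C)=O)c(OC(C)=O)c(OC(C)=O)c2)[C@H]2CO[C@H](c3ccc(OC(C)=O)c(OC(C)=O)c3)[C@@H]12
F5 | step 2 | (4R)-4-{(R)-[tert-butyl(dimethyl)silyl]oxy[3,4,5-tris(benzyloxy)phenyl]methyl}dihydrofuran-2(3H)-one | O=C1C[C@H](CO1)[C@@H](O[Si](C)(C)C(C)(C)C)c1cc(OCc2ccccc2)c(OCc2ccccc2)c(OCc2ccccc2)c1
F6 | step 2 | {[(3R)-3-{(R)-[tert-butyl(dimethyl)silyl]oxy[3,4,5-tris(benzyloxy)phenyl]methyl}-2,3-dihydrofuran-5-yl]oxy}trimethylsilane | C[Si](C)(C)OC1=C[C@H](CO1)[C@@H](O[Si](C)(C)C(C)(C)C)c1cc(OCc2ccccc2)c(OCc2ccccc2)c(OCc2ccccc2)c1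
F7 | step 2 | (3S,4R)-3-{[3,4-bis(benzyloxy)phenyl](hydroxy)methyl}-4-{(R)-[tert-butyl(dimethyl)silyl]oxy[3,4,5-tris(benzyloxy)phenyl]methyl}dihydrofuran-2(3H)-one | O=C1OC[C@H]([C@@H](O[Si](C)(C)C(C)(C)C)c2cc(OCc3ccccc3)c(OCc3ccccc3)c(OCc3ccccc3)c2)[C@H]1C(O)c1ccc(OCc2ccccc2)c(OCc2ccccc2)c1
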